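**Plan**

1. Numbering (ent-kaurane): ring A = C1–C5, C10; oxepane ring B = C5–C6–O–C7–C8–C9–C10; bicyclo[3.2.1]octane (rings C and D) = C8, C9, C11–C16; C20 = methyl on C10; C17 = methyl on C16.
2. Retrosynthesis: remove the epoxide oxygen, the acetates and C17; re-tie the ring B lactol as a C6 acetal bridged to the oxygen on C2; cut ring C at C8–C9 (enolate–alkenyl coupling) and C11–C12 (enolate alkylation) to give a ring A methyl ketone and a ring D iodide.
3. Ring A is then cut at C2–C3 and C4–C5 together, which takes out isobutene. This is possible because C2 carries oxygen, C5 is α to the aldehyde-level C6, and C2–O and C5–C6 are cis-1,4 on ring A. One oxygen can therefore tie C2 to C6 as a dihydropyran whose C2 oxocarbenium and C5=C6 enol ether form a cationic 2-oxadiene with termini C2 and C5.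
4. Forward: hetero-Diels–Alder pyran → ring A by (4+2) with isobutene → ring D joined at C11–C12 → ring C closed at C8–C9 → strain-driven acetal migration to ring B → C17, acetates, lactol, epoxide.
5. Stereochemistry: C1/C10 from the endo rule and the Z-enynal geometry, absolute sense from the chiral chromium catalyst; C2/C5 from anti attack and the bridge; C13 from (R)-cyclohex-3-enecarboxylic acid; C8 by bridging; C16 by exo hydrogenation; C9/C11 by epoxidation anti to the C15–C16 bridge; C6 by anomeric equilibration.

Key step: step 5

Assumption: the C6 lactol hydroxyl of the target is taken to be the anomer favoured at equilibrium, and the (1S,2R)-aminoindanol chromium catalyst of step 4 is taken to attack the enal face that leads to (2S,3R,4R)-6 (its mirror-image complex would be used if the sense is the reverse).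

**Route**

Step 1
Reactants: 1 (Z)-3-methylpent-2-en-4-yn-1-ol
Product: 2 (Z)-3-methylpent-2-en-4-ynal
Conditions: MnO2 (activated, 15 equiv), CH2Cl2, rt
Reagents that add atoms: none
Why: Allylic oxidation with MnO2 is neutral and mild, so the Z geometry (ethynyl cis to the carbonyl carbon) and the terminal alkyne should be kept.

Step 2
Reactants: 3 2-(benzyloxy)acetaldehyde
Product: 4 1,1,2-tris(benzyloxy)ethane
Conditions: BnOH (2.2 equiv), TsOH·H2O (cat.), toluene, Dean–Stark, reflux
Reagents that add atoms: benzyl alcohol, OCc1ccccc1
Why: Acid-catalysed acetalisation with azeotropic removal of water should give the dibenzyl acetal.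

Step 3
Reactants: 4 1,1,2-tris(benzyloxy)ethane
Product: 5 (Z)-1,2-bis(benzyloxy)ethene
Conditions: TMSOTf (1.1 equiv), i-Pr2NEt (1.3 equiv), CH2Cl2, −20 °C → rt
Reagents that add atoms: none
Why: Acetal-to-enol-ether elimination (silyl triflate ionises the acetal, the hindered amine removes the α-proton); the cis-1,2-dialkoxyethene is the expected, thermodynamically preferred isomer.

Step 4
Reactants: 2 (Z)-3-methylpent-2-en-4-ynal; 5 (Z)-1,2-bis(benzyloxy)ethene
Product: 6 (2S,3R,4R)-2,3-bis(benzyloxy)-4-ethynyl-4-methyl-3,4-dihydro-2H-pyran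
Conditions: 5 (2 equiv), CrCl(L) (5 mol %; trivalent chromium; L = dianion of the tridentate Schiff base of (1S,2R)-1-aminoindan-2-ol and 3-(1-adamantyl)-2-hydroxy-5-methylbenzaldehyde), 4 Å MS, neat, rt
Reagents that add atoms: none
Why: Inverse-electron-demand oxa-hetero-Diels–Alder reaction of the enal (as 1-oxadiene) with the enediol ether; the endo transition state puts both benzyloxy groups cis to the "outside" methyl of the Z-enynal (slim ethynyl "inside"), which fixes C1, C2 and C10 relative to each other, and the chiral Lewis acid selects the enal face and so the absolute configuration.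

Step 5
Reactants: 6 (2S,3R,4R)-2,3-bis(benzyloxy)-4-ethynyl-4-methyl-3,4-dihydro-2H-pyran; 7 2-methylpropene (isobutene)
Product: 10 (1S,3S,4R,5R,6R)-3,6-bis(benzyloxy)-5-ethynyl-5,8,8-trimethyl-2-oxabicyclo[2.2.2]octane, via dihydropyranylium triflate 8 (not isolated), via bridged oxocarbenium triflate 9 (not isolated)
Conditions: isobutene (20 equiv, condensed), TMSOTf (0.2 equiv), 2,6-di-tert-butyl-4-methylpyridine (0.3 equiv), 4 Å MS, CH2Cl2, −78 → −40 °C
Reagents that add atoms: none
Why: Proposed new method: TMSOTf ionises the anomeric benzyloxy group of 6 to cation 8, in which the C2 oxocarbenium and the C5=C6 enol ether share the ring oxygen and form a cationic 2-oxadiene with termini C2 and C5; isobutene adds in an asynchronous polar (4+2) cycloaddition, its CH2 bonding to the electrophilic C2 (Prins-type, developing tertiary cation character at C4) and C4 then being captured by the enol ether carbon C5, after which BnOSiMe3 returns the benzyloxy group to the bridged oxocarbenium ion 9 and regenerates the catalyst. The closest known reaction types are the Lewis-acid C-glycosylation of 2-alkoxydihydropyrans by π-nucleophiles, the Prins cyclisation and the oxa-Povarov (4+2) cycloaddition of aryl-substituted oxocarbenium ions with alkenes; new here is a non-aromatic cyclic vinyl oxocarbenium ion combining across its 2,5-positions with an unactivated 1,1-disubstituted alkene. Carbocycle A (C1–C2–C3–C4–C5–C10) closes by 6-exo-trig attack of C4 on C5 through a boat, which seen from the oxygen ring is a 6-endo closure and gives the 2-oxabicyclo[2.2.2]octane. C2 is set by approach of the alkene anti to the adjacent C1 benzyloxy group and the C10 methyl (the face of the slim ethynyl group), C5 is set by the two-carbon bridge, which can only reach the same face, so C2–O and C5–C6 come out cis as the target needs; C6 is an acetal centre of no consequence and any C2 epimer of 6 would converge on the same cation 8. Regiochemistry is fixed by polarity (CH2 to C2, CMe2 to C5, which delivers the C4 gem-dimethyl group); the step needs the facial selectivity just described and capture of the C4 cation by C5 in preference to proton loss, which the proximity and nucleophilicity of the enol ether should secure, while the hindered pyridine removes adventitious acid that would polymerise isobutene or protonate the enol ether.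

Step 6
Reactants: 10 the bridged ethynyl acetal
Product: 11 1-[(1S,3S,4R,5S,6R)-3,6-bis(benzyloxy)-5,8,8-trimethyl-2-oxabicyclo[2.2.2]octan-5-yl]ethanone
Conditions: Ph3PAuNTf2 (2 mol %), 1,4-dioxane/H2O (10:1), 60 °C
Reagents that add atoms: water, O
Why: Gold-catalysed Markovnikov hydration of the terminal alkyne should give the methyl ketone (C9=O, C11 methyl) under neutral conditions that leave the bicyclic acetal and the benzyl ethers untouched.

Step 7
Reactants: 12 (R)-cyclohex-3-ene-1-carboxylic acid
Product: 13 (R)-cyclohex-3-en-1-ylmethanol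
Conditions: LiAlH4 (1.5 equiv), THF, 0 °C → rt
Reagents that add atoms: none
Why: Hydride reduction of the acid gives the primary alcohol without touching the alkene or the stereocentre (future C13).

Step 8
Reactants: 13 (R)-cyclohex-3-en-1-ylmethanol
Product: 14 (R)-tert-butyl(cyclohex-3-en-1-ylmethoxy)dimethylsilane
Conditions: TBSCl (1.2 equiv), imidazole (1.5 equiv), CH2Cl2, rt
Reagents that add atoms: tert-butyldimethylsilyl chloride, CC(C)(C)[Si](C)(C)Cl
Why: Standard silylation masks the alcohol so that it cannot lactonise onto the esters formed next.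

Step 9
Reactants: 14 the silyl ether
Product: 15 dimethyl (3R)-3-{[(tert-butyldimethylsilyl)oxy]methyl}hexanedioate
Conditions: O3, NaOH (2.5 M in MeOH), CH2Cl2, −78 °C
Reagents that add atoms: ozone, [O-][O+]=O; methanol, CO
Why: Ozonolysis in methanolic NaOH converts the ring alkene directly into two methyl esters, giving the 3-substituted adipate with the stereocentre untouched.

Step 10
Reactants: 15 the 3-substituted dimethyl adipate
Product: 16 methyl (4R)-4-{[(tert-butyldimethylsilyl)oxy]methyl}-2-oxocyclopentane-1-carboxylate
Conditions: t-BuOK (1.2 equiv), THF, 0 °C → rt; 1 M HCl quench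
Reagents that add atoms: none
Why: Dieckmann condensation under equilibrating conditions should close through the ester enolate remote from the branch, giving the less hindered β-keto ester (ring D: C8 ester, C15 ketone); the branch carbon is not enolisable.

Step 11
Reactants: 16 the silylated β-keto ester
Product: 17 methyl (4R)-4-(hydroxymethyl)-2-oxocyclopentane-1-carboxylate
Conditions: HF·pyridine, THF, 0 °C → rt
Reagents that add atoms: none
Why: Acidic fluoride removes the primary silyl ether without base-induced retro-Claisen opening of the β-keto ester.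

Step 12
Reactants: 17 the hydroxy β-keto ester
Product: 18 methyl (4R)-4-(iodomethyl)-2-oxocyclopentane-1-carboxylate
Conditions: I2 (1.2 equiv), PPh3 (1.2 equiv), imidazole (1.5 equiv), CH2Cl2, 0 °C → rt
Reagents that add atoms: iodine, II
Why: Appel-type iodination converts the primary alcohol into the iodide (C12) under near-neutral conditions.

Step 13
Reactants: 11 the ring A methyl ketone; 18 the ring D iodide
Product: 21 ring A–ring D diketo ester (C9 ketone joined through C11–C12 to C13), via lithium enolate of ketone 19 (not isolated), via sodium enolate of iodide 20 (not isolated)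
Conditions: 11: LiN(i-Pr)2 (1.05 equiv), THF, −78 °C; 18: NaH (1.05 equiv), THF, 0 °C; combine, DMPU, −78 → 0 °C; AcOH
Reagents that add atoms: none
Why: Enolate alkylation: ketone 11 can enolise only toward its methyl group (C10 is quaternary), and the β-keto ester of 18 is carried as its sodium enolate, which is neither acidic nor electrophilic, so the lithium enolate should displace the primary iodide to form C11–C12.

Step 14
Reactants: 21 the diketo ester
Product: 23 (Z)-enol triflate (C9(OTf)=C11), via dipotassium bis-enolate 22 (not isolated)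
Conditions: KN(SiMe3)2 (2.1 equiv), THF, −78 °C; N-(5-chloropyridin-2-yl)bis(trifluoromethanesulfonyl)imide (1.05 equiv), −78 °C; AcOH
Reagents that add atoms: N-(5-chloropyridin-2-yl)bis(trifluoromethanesulfonyl)imide, FC(F)(F)S(=O)(=O)N(c1ccc(Cl)cn1)S(=O)(=O)C(F)(F)F
Why: A tert-alkyl ketone enolises to the Z enolate (the bulky C10 avoids the C12 chain), and the more nucleophilic ketone enolate oxygen should be triflated in preference to the stabilised β-keto ester enolate, placing OTf cis to C12.

Step 15
Reactants: 23 the (Z)-enol triflate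
Product: 24 tetracyclic β-keto ester (bicyclo[3.2.1]oct-2-ene with C9=C11, C7 methyl ester on C8, C15 ketone; ring A still the bridged acetal)
Conditions: Pd2(dba)3 (5 mol %), Xantphos (12 mol %), K3PO4 (3 equiv), toluene, 90 °C
Reagents that add atoms: none
Why: Palladium-catalysed intramolecular α-alkenylation of the soft β-keto ester enolate with the alkenyl triflate (oxidative addition to zerovalent palladium, C-bound enolate, reductive elimination) closes ring C at C8–C9; only C8–H is acidic enough for K3PO4, and because the tether hangs from C13 the bond must form on its face, so the quaternary C8 is set by the bridge.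

Step 16
Reactants: 24 the tetracyclic β-keto ester
Product: 26 keto alcohol (C7 hydroxymethyl on C8, C15 ketone kept), via lithium enolate of the ketone 25 (not isolated)
Conditions: LiN(SiMe3)2 (1.1 equiv), THF, −78 °C; LiAlH4 (2 equiv), −78 → 0 °C; aqueous KNaC4H4O6
Reagents that add atoms: none
Why: The ketone is protected in situ as its enolate (only C16 can enolise, C8 being a quaternary bridgehead) while LiAlH4 reduces the ester to the primary alcohol, and work-up returns the ketone; retro-aldol loss of formaldehyde is blocked because it would need a bridgehead enolate.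

Step 17
Reactants: 26 the keto alcohol with the bridged benzyl acetal
Product: 27 oxepane methyl acetal (ring B closed C7–O–C6(OMe); free C2–OH; C1–OBn)
Conditions: camphorsulfonic acid (10 mol %), MeOH, rt → 40 °C
Reagents that add atoms: methanol, CO
Why: Acid-catalysed transacetalisation under thermodynamic control: the C2–O–C6 bridge is now strained because C9 has become a fully substituted ring carbon held syn to a C4 methyl, so cleavage of the O–C6 bond lets ring A relax to a chair and the C7 hydroxyl captures the oxocarbenium ion as the seven-membered ring B, methanol replacing the benzyloxy group to give the anomerically favoured acetal.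

Step 18
Reactants: 27 the oxepane methyl acetal
Product: 28 exocyclic enone (C16=C17 methylene next to the C15 ketone)
Conditions: paraformaldehyde (5 equiv), N-methylanilinium trifluoroacetate (1.5 equiv), THF, 65 °C
Reagents that add atoms: formaldehyde (as paraformaldehyde), C=O
Why: Mannich-type α-methylenation (iminium formation, addition of the enol, β-elimination of the amine) can take place only at C16, the sole enolisable position of the ketone.

Step 19
Reactants: 28 the exocyclic enone
Product: 29 diol (C16 methyl endo; C1–OH and C2–OH free)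
Conditions: H2 (1 atm), Pd/C (10 wt %), EtOAc, rt
Reagents that add atoms: none
Why: Hydrogen should add to the exocyclic enone from the exo face of the bicyclo[3.2.1]octane (the side of the one-carbon bridge C14), which places C17 endo as in the target; the benzyl ether is hydrogenolysed in the same operation, and the C9=C11 alkene, flanked by two quaternary carbons, should be too hindered to react.

Step 20
Reactants: 29 the diol
Product: 30 diacetate methyl acetal
Conditions: Ac2O (6 equiv), pyridine, DMAP (0.2 equiv), 40 °C
Reagents that add atoms: acetic anhydride, CC(=O)OC(C)=O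
Why: Acylation of the cis-diol gives the 1,2-diacetate, and acylating C2–OH also removes any path back to the C2–O–C6 bridge.

Step 21
Reactants: 30 the diacetate methyl acetal
Product: 31 lactol (des-epoxy target)
Conditions: AcOH/THF/H2O (3:1:1), 40 °C
Reagents that add atoms: water, O
Why: Mild aqueous acid hydrolyses the methyl acetal to the lactol without cleaving the acetates or enolising C16, and the lactol settles in its favoured anomer.

Step 22
Reactants: 31 the lactol
Product: 32 CNP0210140.1
Conditions: mCPBA (1.3 equiv), NaHCO3, CH2Cl2, 0 °C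
Reagents that add atoms: 3-chloroperoxybenzoic acid, OOC(=O)c1cccc(Cl)c1
Why: Peracid epoxidation (Prilezhaev reaction) of the trisubstituted alkene is expected on the face syn to the one-carbon bridge C14 and anti to the C15–C16 bridge with its endo methyl, as is usual for bicyclo[3.2.1]oct-2-enes, which gives the 9,11-epoxide of the target; the buffered conditions should spare lactol, ketone and acetates.

**Compound list**

1 | (Z)-3-methylpent-2-en-4-yn-1-ol | C#C/C(C)=C\CO | starting material
2 | (Z)-3-methylpent-2-en-4-ynal | C#C/C(C)=C\C=O | intermediate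
3 | 2-(benzyloxy)acetaldehyde | O=CCOCc1ccccc1 | starting material
4 | 1,1,2-tris(benzyloxy)ethane | C(COCc1ccccc1)(OCc1ccccc1)OCc1ccccc1 | intermediate
5 | (Z)-1,2-bis(benzyloxy)ethene | c1ccccc1CO/C=C\OCc1ccccc1 | intermediate
6 | (2S,3R,4R)-2,3-bis(benzyloxy)-4-ethynyl-4-methyl-3,4-dihydro-2H-pyran (both OBn and the methyl on one face) | C#C[C@]1(C)[C@@H](OCc2ccccc2)[C@@H](OCc2ccccc2)OC=C1 | intermediate
7 | 2-methylpropene (isobutene) | CC(C)=C | starting material
8 | dihydropyranylium (cyclic 2-oxadienyl) triflate from 6 | C#C[C@]1(C)[C@@H](OCc2ccccc2)C=[O+]C=C1.[O-]S(=O)(=O)C(F)(F)F | intermediate (not isolated)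
9 | bridged 2-oxabicyclo[2.2.2]oct-2-enium triflate | C#C[C@]1(C)[C@@H](OCc3ccccc3)[C@@H]2CC(C)(C)[C@H]1C=[O+]2.[O-]S(=O)(=O)C(F)(F)F | intermediate (not isolated)
10 | (1S,3S,4R,5R,6R)-3,6-bis(benzyloxy)-5-ethynyl-5,8,8-trimethyl-2-oxabicyclo[2.2.2]octane (acetal carbon drawn as one epimer; its configuration is of no consequence) | C#C[C@]1(C)[C@@H](OCc3ccccc3)[C@@H]2CC(C)(C)[C@H]1[C@@H](OCc4ccccc4)O2 | intermediate
11 | 1-[(1S,3S,4R,5S,6R)-3,6-bis(benzyloxy)-5,8,8-trimethyl-2-oxabicyclo[2.2.2]octan-5-yl]ethanone | CC(=O)[C@]1(C)[C@@H](OCc3ccccc3)[C@@H]2CC(C)(C)[C@H]1[C@@H](OCc4ccccc4)O2 | intermediate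
12 | (R)-cyclohex-3-ene-1-carboxylic acid | O=C(O)[C@H]1CC=CCC1 | starting material
13 | (R)-cyclohex-3-en-1-ylmethanol | OC[C@H]1CC=CCC1 | intermediate
14 | (R)-tert-butyl(cyclohex-3-en-1-ylmethoxy)dimethylsilane | CC(C)(C)[Si](C)(C)OC[C@H]1CC=CCC1 | intermediate
15 | dimethyl (3R)-3-{[(tert-butyldimethylsilyl)oxy]methyl}hexanedioate | COC(=O)C[C@H](CO[Si](C)(C)C(C)(C)C)CCC(=O)OC | intermediate
16 | methyl (4R)-4-{[(tert-butyldimethylsilyl)oxy]methyl}-2-oxocyclopentane-1-carboxylate (C1 epimers/enol) | COC(=O)C1C[C@@H](CO[Si](C)(C)C(C)(C)C)CC1=O | intermediate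
17 | methyl (4R)-4-(hydroxymethyl)-2-oxocyclopentane-1-carboxylate (C1 epimers/enol) | COC(=O)C1C[C@@H](CO)CC1=O | intermediate
18 | methyl (4R)-4-(iodomethyl)-2-oxocyclopentane-1-carboxylate (C1 epimers/enol) | COC(=O)C1C[C@@H](CI)CC1=O | intermediate
19 | lithium enolate of ketone 11 | [Li+].C=C([O-])[C@]1(C)[C@@H](OCc3ccccc3)[C@@H]2CC(C)(C)[C@H]1[C@@H](OCc4ccccc4)O2 | intermediate (not isolated)
20 | sodium enolate of β-keto ester iodide 18 | [Na+].COC(=O)C1=C([O-])C[C@H](CI)C1 | intermediate (not isolated)
21 | diketo ester: 11 alkylated at its methyl carbon (C11) by the CH2 (C12) of 18 (cyclopentane C1 epimers/enol) | COC(=O)C1C[C@@H](CCC(=O)[C@]2(C)[C@@H](OCc3ccccc3)[C@@H]4CC(C)(C)[C@H]2[C@@H](OCc5ccccc5)O4)CC1=O | intermediate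
22 | dipotassium bis-enolate of 21 (Z ketone enolate) | [K+].[K+].COC(=O)C1=C([O-])C[C@H](C/C=C(\[O-])[C@]2(C)[C@@H](OCc3ccccc3)[C@@H]4CC(C)(C)[C@H]2[C@@H](OCc5ccccc5)O4)C1 | intermediate (not isolated)
23 | (Z)-enol triflate of 21 at C9 (OTf cis to C12) | COC(=O)C1C[C@@H](C/C=C(\OS(=O)(=O)C(F)(F)F)[C@]2(C)[C@@H](OCc3ccccc3)[C@@H]4CC(C)(C)[C@H]2[C@@H](OCc5ccccc5)O4)CC1=O | intermediate
24 | tetracyclic β-keto ester: methyl 7-oxobicyclo[3.2.1]oct-2-ene-1-carboxylate core carrying the bridged ring A acetal on C2 of the bicycle (C9) | COC(=O)[C@@]34C[C@@H](CC=C3[C@]5(C)[C@@H](OCc6ccccc6)[C@@H]7CC(C)(C)[C@H]5[C@@H](OCc8ccccc8)O7)CC4=O | intermediate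
25 | lithium enolate (C15–O, C15=C16) of 24 | [Li+].COC(=O)[C@@]34C[C@@H](CC=C3[C@]5(C)[C@@H](OCc6ccccc6)[C@@H]7CC(C)(C)[C@H]5[C@@H](OCc8ccccc8)O7)C=C4[O-] | intermediate (not isolated)
26 | keto alcohol: as 24 with CO2Me reduced to CH2OH (C7) | OC[C@@]34C[C@@H](CC=C3[C@]5(C)[C@@H](OCc6ccccc6)[C@@H]7CC(C)(C)[C@H]5[C@@H](OCc8ccccc8)O7)CC4=O | intermediate
27 | oxepane methyl acetal: ring B closed, C2–OH free, C1–OBn, C15 ketone, C9=C11 | O[C@H]1CC(C)(C)[C@H]2[C@H](OC)OC[C@@]34C[C@@H](CC=C3[C@]2(C)[C@H]1OCc5ccccc5)CC4=O | intermediate
28 | exocyclic enone: as 27 with a C16=C17 methylene | O[C@H]1CC(C)(C)[C@H]2[C@H](OC)OC[C@@]34C[C@@H](CC=C3[C@]2(C)[C@H]1OCc5ccccc5)C(=C)C4=O | intermediate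
29 | diol: C16 methyl endo, C1–OH and C2–OH free, C6 methyl acetal | O[C@H]1CC(C)(C)[C@H]2[C@H](OC)OC[C@@]34C[C@@H](CC=C3[C@]2(C)[C@H]1O)[C@@H](C)C4=O | intermediate
30 | 1,2-diacetate methyl acetal | CC(=O)O[C@H]1CC(C)(C)[C@H]2[C@H](OC)OC[C@@]34C[C@@H](CC=C3[C@]2(C)[C@H]1OC(C)=O)[C@@H](C)C4=O | intermediate
31 | lactol with C9=C11 alkene (des-epoxy target) | CC(=O)O[C@H]1CC(C)(C)[C@H]2[C@H](O)OC[C@@]34C[C@@H](CC=C3[C@]2(C)[C@H]1OC(C)=O)[C@@H](C)C4=O | intermediate
32 | CNP0210140.1 | CC(=O)O[C@H]1CC(C)(C)[C@H]2[C@H](O)OC[C@@]34C[C@@H](C[C@H]5O[C@]53[C@]2(C)[C@H]1OC(C)=O)[C@@H](C)C4=O | target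

**Count and risks**

Total step count: 22. Longest linear sequence: 16 steps (12 → 32, steps 7–22).

Steps most likely to fail:

Step 5 (proposed new method). What may go wrong: loss of a proton from the developing C4 cation (ene-type C-methallylation instead of ring closure), cationic oligomerisation of isobutene, or poor facial selectivity at C2. Fallback with known chemistry, setting out from 6 and returning at 10: Mukaiyama-type C-glycosylation of 6 with 2-(trimethylsilyloxy)propene (TMSOTf cat., CH2Cl2, −78 °C) should give the C2 acetonyl dihydropyran F1, anti to the C1 benzyloxy group. Addition of MeMgBr (excess, THF, −78 → 0 °C) gives the tertiary alcohol F2. BF3·OEt2 with benzyl alcohol (CH2Cl2, −78 °C) then ionises the tertiary alcohol, the C4 cation is captured by the enol ether at C5 (tert-alkylation of an enol ether, cation–olefin cyclisation) and benzyl alcohol closes the acetal to give 10.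

Step 15. What may go wrong: slow reductive elimination to the very congested C8–C9 bond, with O-alkenylation or loss of the triflate taking over. Fallback setting out from 21 and returning at 24: soft enolisation of the β-keto ester (TiCl4, Et3N, CH2Cl2, −78 → 0 °C) and intramolecular aldol addition of C8 to the C9 ketone should give the bridged tertiary alcohol F3 (C9 configuration of no consequence). Dehydration toward C11, the only neighbouring carbon that bears hydrogen (SOCl2, pyridine, 0 °C), gives 24.

Step 22. What may go wrong: poor facial selectivity, the peracid attacking anti to the axial C20 methyl (syn to the C15–C16 bridge) and giving the epimeric epoxide. Fallback setting out from 30 and returning at 32: NBS in wet THF (0 °C) forms the bromonium ion on that same face and water opens it anti, giving the bromohydrin F4. DBU (CH2Cl2, rt) closes the epoxide on the required face to give the epoxy methyl acetal F5. Hydrolysis of the acetal (pyridinium tosylate, acetone–water, rt) gives 32.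

Further compounds
F1 | step 5 | 1-[(2S,3R,4R)-3-(benzyloxy)-4-ethynyl-4-methyl-3,4-dihydro-2H-pyran-2-yl]propan-2-one | C#C[C@]1(C)[C@@H](OCc2ccccc2)[C@H](CC(C)=O)OC=C1
F2 | step 5 | tertiary alcohol from F1 (C2 side chain CH2C(CH3)2OH) | C#C[C@]1(C)[C@@H](OCc2ccccc2)[C@H](CC(C)(C)O)OC=C1
F3 | step 15 | bridged aldol adduct (C9 tertiary alcohol; saturated precursor of 24) | COC(=O)[C@@]34C[C@@H](CC[C@]3(O)[C@]5(C)[C@@H](OCc6ccccc6)[C@@H]7CC(C)(C)[C@H]5[C@@H](OCc8ccccc8)O7)CC4=O
F4 | step 22 | bromohydrin of 30 (C9–OH, C11–Br, trans) | CC(=O)O[C@H]1CC(C)(C)[C@H]2[C@H](OC)OC[C@@]34C[C@@H](C[C@H](Br)[C@]3(O)[C@]2(C)[C@H]1OC(C)=O)[C@@H](C)C4=O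
F5 | step 22 | 9,11-epoxy methyl acetal (methyl acetal of 32) | CC(=O)O[C@H]1CC(C)(C)[C@H]2[C@H](OC)OC[C@@]34C[C@@H](C[C@H]5O[C@]53[C@]2(C)[C@H]1OC(C)=O)[C@@H](C)C4=O
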